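Time first: the 6.0 h asked is twice the 3.00 h of the last epsilon reading, so Wednesday's end has to be extrapolated.

common to all: Q 0.31 M
- epsilon: J 0.40 M; run made earlier
- theta: J 0.77 M; run made earlier
- Wednesday's: J 0.372 M; time 6.0 h
- Monday's: J 0.310 M; time 6.0 h
- Friday's: J 0.620 M; time 6.0 h

| run | time / h | Z / % | Q / % |
|---|---|---|---|
| epsilon | 0.417 | 27.1 | 50.6 |
| epsilon | 0.833 | 18.6 | 42.3 |
| epsilon | 1.33 | 15.0 | 32.6 |
| epsilon | 1.50 | 13.4 | 31.3 |
| epsilon | 2.00 | 10.6 | 25.9 |
| epsilon | 2.50 | 9.4 | 21.9 |
| epsilon | 3.00 | 8.5 | 18.6 |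
| theta | 0.167 | 38.6 | 42.1 |
| theta | 0.500 | 23.7 | 28.7 |
| theta | 0.833 | 17.1 | 20.1 |
| theta | 1.33 | 11.6 | 12.4 |
| theta | 2.00 | 7.6 | 7.3 |
| theta | 2.50 | 5.9 | 4.0 |
| theta | 3.00 | 5.0 | 4.3 |

(scatter of a reading: 0.5 percentage points)

- which of these holds the largest part of the Q at the end of Wednesday's (Z / G / Q)
- which of these holds the largest part of the Q at the end of Monday's (Z / G / Q)
- which of these holds the largest part of the Q at the end of Friday's (Z / G / Q)
- amount of Z at the end of Wednesday's, in percent of the Q charged



**Halving time.** In the epsilon run, Q at a later time roughly follows its first reading divided by one plus the elapsed time over a halving time. From 50.6 % at 0.417 h and 25.9 % at 2.00 h, that time reads 1.66 h. The same reckoning on theta reads 0.608 h.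

**Which inputs matter.** Q is charged at 0.31 M in both runs and in Wednesday's, so it needs no correction. The scatter is 0.5 percentage points on a reading of 25.9 %, which I accept. The time is exact, so the risk lies in the extrapolation. J is the sensitive input: going from 0.40 M to 0.77 M, the halving time falls as [J] to the power 1.53, taken negative.

**My number.** Wednesday's charge of 0.372 M therefore gives a halving time, an apparent second-order half-life of Q, of 1.86 h. Starting from the same first reading, Q at 6.0 h comes to 12.6 %. Z over Q read 0.457 at the last epsilon reading. Scaled by the J charged, this puts Wednesday's Z at 5.36 %. G is not among the readings, and the remainder is only its ceiling, so I rank Q above Z and leave G open.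

**The forecast.** It names G for Wednesday's, G for Monday's and G for Friday's, with Z at 5 %: “G dominates in all three”.

**The flask.** Among the three asked, the largest is Q on Wednesday's, Q on Monday's and G on Friday's, and Wednesday's Z is 4.95 %.

    D + Z → L (k = 0.00380 L mol⁻¹ s⁻¹)
    Z + J ⇌ D + G (K = 0.370, k = 5.00 × 10⁻⁴ L mol⁻¹ s⁻¹)
    Q + J ⇌ D + Z (K = 0.280, k = 0.00680 L mol⁻¹ s⁻¹)
    Z → E (k = 2.30 × 10⁻⁶ s⁻¹)

**Where it goes.** Wednesday's Q ends at 11.5 % against my 12.6 %, and the flask holds more as L, at 77.9 %, than as G, at 5.08 %. The step from D + Z to L is the largest single effect on Wednesday's Z: in the run without that step, Z ends at 24.1 %, not 4.95 %, and the answer for Friday's changes.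

**Second flask.** Stopped at 2.5 h, Wednesday's flask should, with the halving time of 1.86 h, hold Q at 23.8 % and Z at 10.1 %. It holds 25.0 % and 9.79 %.

All runs come from a simulation for substances that don't exist, noise included.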